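All runs are calculated with constants of no real substance; the scatter is artificial.

The flask carries a small charge less of protic impurity than the autumn run, 0.600 M against 0.90 M on the same substrate, so I borrow the autumn readings for its start and reckon the rest as a correction.

| flask | substrate | gas phase | protic impurity | remark | time |
|---|---|---|---|---|---|
| summer | 1.5 M | 200 mM (held) | 0.60 M | run made earlier |  |
| autumn | 3 M | 200 mM (held) | 0.90 M | run made earlier |  |
| flask | 3.0 M | 200 mM (held) | 0.600 M |  | 5.0 min |

| run | time / min | target / % | substrate / % |
|---|---|---|---|
| summer | 0.417 | 7.9 | 74.3 |
| summer | 1.33 | 20.7 | 43.1 |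
| summer | 2.00 | 26.8 | 30.2 |
| summer | 3.00 | 31.5 | 19.4 |
| summer | 5.00 | 33.7 | 9.6 |
| summer | 6.00 | 34.4 | 6.5 |
| autumn | 0.500 | 7.7 | 58.7 |
| autumn | 1.50 | 16.8 | 27.0 |
| autumn | 3.00 | 23.6 | 13.8 |
| autumn | 4.00 | 24.0 | 8.9 |
| autumn | 6.00 | 23.7 | 4.1 |

(standard deviation of a reading: 0.5 percentage points)

- in percentages every species weighs as the substrate in it: one self-condensation product counts as two
- at the start none of the gas is dissolved
- candidate steps: substrate + dissolved gas -> target; gas phase <-> dissolved gas; dissolved gas + target -> over-reacted product; dissolved gas -> decomposed reagent; dissolved gas + protic impurity -> quenched reagent; 2 substrate -> self-condensation product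

1. amount of target at 5.0 min, in percent of the substrate charged
2. the change that raises the amount of target at 5.0 min, in percent of the substrate charged most ("none" if none brings more than 2 percentage points) (larch / alder / none)
3. amount of target at 5.0 min, in percent of the substrate charged, after alder

- larch: doubling the transfer coefficient of the gas phase, all else as stated
- alder: doubling the saturation concentration of gas phase, all else as stated

Substrate, at concentration S, leaves by capture with dissolved gas, pseudo-first-order while that gas holds steady, and by self-condensation, second order in S. I therefore use the crossover concentration S*, at which both take substrate equally fast: the share reaching target is S*/(S*+S), and target made between two concentrations is S* ln[(S*+higher)/(S*+lower)].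

Between its first two readings the summer run, with the flask's concentration of impurity, has mean S 0.880 M and share 41.0%, so S* reads about 0.613 M. Late in the autumn run target stays flat while substrate still feeds it, which reads as over-reaction at 0.0839 /min. Counting target at 24.0% from 1.50 min on, I estimate that the flask loses 7.1 percentage points. Taking S from 1.76 M at 0.500 min to 0.181 M at 5.0 min, I get 23.0%.

The weak link is the summer share, which ignores target already over-reacted. Adding back 1.1 points gives a reading of S* of about 0.707 M, and I commit to 24.7%.

The forecast says 25% (23% to 27.5%), alder, and 29% (26% to 33%), since “Faster capture beats self-condensation”, and its first number stands slightly above mine.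

The flask gives 24.8%, and alder gives 28.0%, with self-condensation product at 61.8% in the unchanged flask at 5.00 min. From 0.500 min to 5.00 min, S* predicts 24 points of target made, and the flask holds 24 points more target and over-reacted product. For the same flask read at 12 min, S* predicts 29 points made since 0.500 min, and that flask holds 29 points more of the two.

    substrate + dissolved gas → target (k = 0.0250 /M/s)
    gas phase ⇌ dissolved gas, rate k2*(csat - [dissolved gas]) (kL = 0.550 /s)
    dissolved gas + target → over-reacted product (k = 0.00680 /M/s)
    dissolved gas → decomposed reagent (k = 0.00410 /s)
    dissolved gas + protic impurity → quenched reagent (k = 0.470 /M/s)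
    2 substrate → self-condensation product (k = 0.00320 /M/s)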